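The benzene ring of the chromene (ring A) is built, not bought: a [4+2] cycloaddition of a dihydropyran-based silyl ketene acetal diene with but-3-yn-2-one forms C4a–C5 and C6–C7, and loss of methanol aromatizes the adduct. The step exploits the 1,3-relationship of the ring oxygens at C8a (O1) and C7 across C8, together with the two-carbon chain on C6, so acetyl, phenol and pyran oxygen arrive in fixed positions. The precursor is 6-(2-methoxy-2-silyloxyethenyl)-2,2-dimethyl-3,4-dihydro-2H-pyran. The (S)-carbinol then comes from asymmetric ketone hydrogenation and the Z enol ether from a stereoretentive copper-catalysed O-vinylation with a geometrically defined vinyl iodide.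

Key step: step 4

Remarks on the chemistry
- Ring size: the oxane ring of the diene requires a δ-hydroxy β-keto ester. Opening 2,2-dimethyloxirane with an acetoacetate dianion would give the γ-hydroxy homologue, which closes to a five-membered 2-alkylidene-oxolane, so the chain is assembled from the six-membered lactone 1 and an acetate enolate.
- Lactone 1 is assumed to be a catalogue compound.
- Lactol 4 is racemic. The ketene acetal geometry of 6 and 7 and the configuration of cycloadduct 9 are uncontrolled and are erased on aromatization, so their SMILES carry no descriptors there.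
- Target configuration: the carbinol carbon is (S) (O > aryl > CH3 > H), and the enol ether is Z (ether oxygen cis to CH2OH, trans to the aryl group).

Step 1
Reactants: 1 6,6-dimethyloxan-2-one; 2 methyl acetate
Product: 4 methyl 2-(2-hydroxy-6,6-dimethyloxan-2-yl)acetate, via lithium enolate 3 (not isolated)
Conditions: LiN(iPr)2 (2.2 equiv, commercial solution), 2 (2.2 equiv), THF, −78 °C; then 1, −78 °C; AcOH quench
Reagents that add atoms: none
Why: Claisen-type addition of the lithium ester enolate to the lactone carbonyl should stop after one addition because the β-keto ester released on ring opening is deprotonated at once by the second equivalent of enolate, and on work-up the δ-hydroxy β-keto ester closes to the six-membered hemiketal 4 (racemic, in equilibrium with its open-chain form).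

Step 2
Reactants: 4 methyl 2-(2-hydroxy-6,6-dimethyloxan-2-yl)acetate
Product: 5 methyl (2E)-2-(6,6-dimethyloxan-2-ylidene)acetate
Conditions: PPTS (5 mol%), 4 Å molecular sieves, toluene, 60 °C
Reagents that add atoms: none
Why: Mild acid-catalysed dehydration of the hemiketal should give the exocyclic enol ether conjugated with the ester (a vinylogous carbonate), the thermodynamically preferred alkene with the ester trans to the ring oxygen, while the weak acid avoids ionizing the tertiary C–O bond.

Step 3
Reactants: 5 methyl (2E)-2-(6,6-dimethyloxan-2-ylidene)acetate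
Product: 7 6-[2-methoxy-2-(trimethylsilyloxy)ethenyl]-2,2-dimethyl-3,4-dihydro-2H-pyran, via lithium dienolate 6 (not isolated)
Conditions: LiN(iPr)2 (1.1 equiv, commercial solution), THF, −78 °C; Me3SiCl (1.3 equiv), −78 °C → rt; pentane, filtration under argon, used at once
Reagents that add atoms: chlorotrimethylsilane, C[Si](C)(C)Cl
Why: Kinetic γ-deprotonation of the β-alkoxy enoate at the ring methylene cis to the ester gives the extended enolate, which the chlorosilane traps on oxygen, the standard dienolate O-silylation route to 1-alkoxy-1-silyloxy-3-oxy-1,3-dienes.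

Step 4
Reactants: 7 6-[2-methoxy-2-(trimethylsilyloxy)ethenyl]-2,2-dimethyl-3,4-dihydro-2H-pyran; 8 but-3-yn-2-one
Product: 10 1-(7-hydroxy-2,2-dimethyl-3,4-dihydro-2H-chromen-6-yl)ethan-1-one, via cycloadduct 9 (not isolated)
Conditions: toluene, 0 °C → rt, argon, no Lewis acid; then 1 M aq. HCl, THF, rt
Reagents that add atoms: none
Why: The electron-rich diene 7 and the ynone 8 should combine in an asynchronous, polarized [4+2] cycloaddition in which the nucleophilic ring carbon C5 of the dihydropyran (future C4a) bonds to the alkyne terminus (future C5) and the ketene acetal carbon (future C7) to the acetyl-bearing carbon (future C6), giving the cyclohexa-1,4-diene 9; aqueous acid then removes the silyl group of the mixed ketal at C7, methanol is expelled, and the resulting dienone tautomerizes to the phenol 10, held by a hydrogen bond to the acetyl group. The closest known reaction type is the Diels–Alder/aromatization of 1-alkoxy-1-silyloxy-3-oxy-1,3-dienes with acetylenic ketones to resorcinol derivatives. The carbocycle (ring A) is closed by an intermolecular [4π+2π] cycloaddition, both new σ-bonds forming suprafacially between the diene termini and the two alkyne carbons, not by cyclization of a tethered chain. No stereocentre survives, since C4a and C7 of 9 are transient and are erased on aromatization. The step needs regioselectivity, secured by the match of the largest HOMO coefficient at the diene terminus remote from the acetal with the largest LUMO coefficient at the β-carbon of the ynone, and it needs the concerted pathway to win over a conjugate-addition/aldol sequence, which is favoured by running it thermally without Lewis acid. The dihydropyran ring holds its C4 methylene on the outward side of the diene terminus, so the s-cis conformer is accessible.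

Step 5
Reactants: 10 1-(7-hydroxy-2,2-dimethyl-3,4-dihydro-2H-chromen-6-yl)ethan-1-one
Product: 11 1-(7-methoxy-2,2-dimethyl-3,4-dihydro-2H-chromen-6-yl)ethan-1-one
Conditions: MeI (3 equiv), K2CO3 (3 equiv), acetone, reflux
Reagents that add atoms: iodomethane, CI
Why: Williamson O-alkylation of the phenoxide; the hydrogen-bonded ortho-acyl phenol needs the carbonate base at reflux but is otherwise unexceptional.

Step 6
Reactants: 11 1-(7-methoxy-2,2-dimethyl-3,4-dihydro-2H-chromen-6-yl)ethan-1-one
Product: 12 1-(7-methoxy-2,2-dimethyl-2H-chromen-6-yl)ethan-1-one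
Conditions: DDQ (1.3 equiv), benzene, reflux
Reagents that add atoms: none
Why: Quinone dehydrogenation: DDQ abstracts hydride from benzylic C4, whose cation is stabilized by O1 and by the para 7-methoxy group, and loss of a C3 proton gives the 2H-chromene, a standard conversion of 2,2-dimethylchromans.

Step 7
Reactants: 12 1-(7-methoxy-2,2-dimethyl-2H-chromen-6-yl)ethan-1-one
Product: 13 (1S)-1-(7-methoxy-2,2-dimethyl-2H-chromen-6-yl)ethan-1-ol
Conditions: H2 (8 atm), trans-RuCl2[(R)-xylbinap][(R)-daipen] (0.2 mol%), t-BuOK (2 mol%), i-PrOH, 25 °C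
Reagents that add atoms: none
Why: Noyori asymmetric hydrogenation with the RuCl2(diphosphine)(diamine)/base system reduces aryl methyl ketones and leaves olefins untouched; by analogy with acetophenone, where the (S,S) catalyst gives the (R) alcohol, the (R,R) catalyst should deliver hydride to the Re face and set the (S) carbinol centre, and the basic medium spares the ionization-prone benzylic alcohol.

Step 8
Reactants: 14 2-iodo-5-methylphenol
Product: 15 (2-iodo-5-methylphenoxy)tri(propan-2-yl)silane
Conditions: iPr3SiCl (1.1 equiv), imidazole (2 equiv), DMF, rt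
Reagents that add atoms: chlorotri(propan-2-yl)silane, CC(C)[Si](Cl)(C(C)C)C(C)C
Why: Imidazole-promoted silylation of the phenol; the bulky silyl group is chosen to survive the Grignard and carbonate steps and to fall to fluoride at the end.

Step 9
Reactants: 15 (2-iodo-5-methylphenoxy)tri(propan-2-yl)silane; 16 prop-2-yn-1-ol
Product: 19 (2Z)-3-iodo-2-[4-methyl-2-(triisopropylsilyloxy)phenyl]prop-2-en-1-ol, via arylmagnesium iodide 17 (not isolated), via oxamagnesole chelate 18 (not isolated)
Conditions: Mg turnings, THF, rt; then 16 (0.4 equiv relative to 15), CuI (10 mol% relative to 16), THF, 0 °C → 40 °C; then I2, THF, −20 °C → 0 °C; aq. NH4Cl/Na2S2O3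
Reagents that add atoms: iodine, II
Why: Copper-catalysed anti-carbomagnesiation of propargyl alcohol: the aryl group adds to C2 and magnesium ends up on C3 cis to the alkoxymethyl group in a five-membered chelate, so iodinolysis with retention places iodine cis to CH2OH and fixes the Z geometry of the future enol ether.

Step 10
Reactants: 19 (2Z)-3-iodo-2-[4-methyl-2-(triisopropylsilyloxy)phenyl]prop-2-en-1-ol
Product: 20 tert-butyl{[(2Z)-3-iodo-2-[4-methyl-2-(triisopropylsilyloxy)phenyl]prop-2-en-1-yl]oxy}dimethylsilane
Conditions: t-BuMe2SiCl (1.2 equiv), imidazole (2 equiv), CH2Cl2, 0 °C → rt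
Reagents that add atoms: tert-butyl(chloro)dimethylsilane, CC(C)(C)[Si](C)(C)Cl
Why: Standard silylation of the primary allylic alcohol, which prevents it from competing as a nucleophile in the C–O coupling.

Step 11
Reactants: 13 (1S)-1-(7-methoxy-2,2-dimethyl-2H-chromen-6-yl)ethan-1-ol; 20 tert-butyl{[(2Z)-3-iodo-2-[4-methyl-2-(triisopropylsilyloxy)phenyl]prop-2-en-1-yl]oxy}dimethylsilane
Product: 21 tert-butyl{[(2Z)-3-[(1S)-1-(7-methoxy-2,2-dimethyl-2H-chromen-6-yl)ethoxy]-2-[4-methyl-2-(triisopropylsilyloxy)phenyl]prop-2-en-1-yl]oxy}dimethylsilane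
Conditions: 20 (1.3 equiv), CuI (10 mol%), 3,4,7,8-tetramethyl-1,10-phenanthroline (20 mol%), Cs2CO3 (2 equiv), toluene, 80 °C, argon
Reagents that add atoms: none
Why: Ullmann-type copper-catalysed C–O cross-coupling of a vinyl iodide with an aliphatic alcohol, known for secondary alcohols and 2,2-disubstituted vinyl iodides, proceeds with retention of alkene geometry and never breaks the carbinol C–O bond, so the Z enol ether and the (S) centre are both carried through.

Step 12
Reactants: 21 tert-butyl{[(2Z)-3-[(1S)-1-(7-methoxy-2,2-dimethyl-2H-chromen-6-yl)ethoxy]-2-[4-methyl-2-(triisopropylsilyloxy)phenyl]prop-2-en-1-yl]oxy}dimethylsilane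
Product: 22 (2Z)-2-(2-hydroxy-4-methylphenyl)-3-[(1S)-1-(7-methoxy-2,2-dimethyl-2H-chromen-6-yl)ethoxy]prop-2-en-1-ol
Conditions: Bu4NF (2.5 equiv), THF, 0 °C → rt; aq. NaHCO3 work-up; chromatography on Et3N-deactivated silica
Reagents that add atoms: none
Why: Fluoride-induced cleavage of both silyl ethers under non-acidic conditions, which the acid-labile benzylic enol ether, the chromene and the stereocentre should tolerate.

Compound list
1 | 6,6-dimethyloxan-2-one | CC1(C)CCCC(=O)O1 | starting material
2 | methyl acetate | COC(C)=O | starting material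
3 | lithium 1-methoxyethenolate (lithium enolate of methyl acetate) | [Li]OC(=C)OC | intermediate (not isolated)
4 | methyl 2-(2-hydroxy-6,6-dimethyloxan-2-yl)acetate (racemic lactol) | COC(=O)CC1(O)CCCC(C)(C)O1 | intermediate
5 | methyl (2E)-2-(6,6-dimethyloxan-2-ylidene)acetate | COC(=O)/C=C1\CCCC(C)(C)O1 | intermediate
6 | lithium 2-(6,6-dimethyl-5,6-dihydro-4H-pyran-2-yl)-1-methoxyethenolate (lithium dienolate of 5) | [Li]OC(OC)=CC1=CCCC(C)(C)O1 | intermediate (not isolated)
7 | 6-[2-methoxy-2-(trimethylsilyloxy)ethenyl]-2,2-dimethyl-3,4-dihydro-2H-pyran | COC(O[Si](C)(C)C)=CC1=CCCC(C)(C)O1 | intermediate (key-step precursor)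
8 | but-3-yn-2-one | CC(=O)C#C | starting material
9 | 1-[7-methoxy-2,2-dimethyl-7-(trimethylsilyloxy)-3,4,4a,7-tetrahydro-2H-chromen-6-yl]ethan-1-one (cycloadduct, stereoisomer mixture) | CC(=O)C1=CC2CCC(C)(C)OC2=CC1(OC)O[Si](C)(C)C | intermediate (not isolated)
10 | 1-(7-hydroxy-2,2-dimethyl-3,4-dihydro-2H-chromen-6-yl)ethan-1-one (6-acetyl-7-hydroxy-2,2-dimethylchroman) | CC(=O)c1cc2CCC(C)(C)Oc2cc1O | intermediate (key-step product)
11 | 1-(7-methoxy-2,2-dimethyl-3,4-dihydro-2H-chromen-6-yl)ethan-1-one | COc1cc2OC(C)(C)CCc2cc1C(C)=O | intermediate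
12 | 1-(7-methoxy-2,2-dimethyl-2H-chromen-6-yl)ethan-1-one | COc1cc2OC(C)(C)C=Cc2cc1C(C)=O | intermediate
13 | (1S)-1-(7-methoxy-2,2-dimethyl-2H-chromen-6-yl)ethan-1-ol | COc1cc2c(cc1[C@H](C)O)C=CC(C)(C)O2 | intermediate
14 | 2-iodo-5-methylphenol | Cc1ccc(I)c(O)c1 | starting material
15 | (2-iodo-5-methylphenoxy)tri(propan-2-yl)silane | Cc1ccc(I)c(O[Si](C(C)C)(C(C)C)C(C)C)c1 | intermediate
16 | prop-2-yn-1-ol | OCC#C | starting material
17 | [4-methyl-2-(triisopropylsilyloxy)phenyl]magnesium iodide | Cc1ccc([Mg]I)c(O[Si](C(C)C)(C(C)C)C(C)C)c1 | intermediate (not isolated)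
18 | 4-[4-methyl-2-(triisopropylsilyloxy)phenyl]-2,5-dihydro-1,2-oxamagnesole | Cc1ccc(C2=C[Mg]OC2)c(O[Si](C(C)C)(C(C)C)C(C)C)c1 | intermediate (not isolated)
19 | (2Z)-3-iodo-2-[4-methyl-2-(triisopropylsilyloxy)phenyl]prop-2-en-1-ol | I/C=C(\CO)c1ccc(C)cc1O[Si](C(C)C)(C(C)C)C(C)C | intermediate
20 | tert-butyl{[(2Z)-3-iodo-2-[4-methyl-2-(triisopropylsilyloxy)phenyl]prop-2-en-1-yl]oxy}dimethylsilane | I/C=C(\CO[Si](C)(C)C(C)(C)C)c1ccc(C)cc1O[Si](C(C)C)(C(C)C)C(C)C | intermediate
21 | tert-butyl{[(2Z)-3-[(1S)-1-(7-methoxy-2,2-dimethyl-2H-chromen-6-yl)ethoxy]-2-[4-methyl-2-(triisopropylsilyloxy)phenyl]prop-2-en-1-yl]oxy}dimethylsilane | COc1cc2c(cc1[C@H](C)O/C=C(\CO[Si](C)(C)C(C)(C)C)c1ccc(C)cc1O[Si](C(C)C)(C(C)C)C(C)C)C=CC(C)(C)O2 | intermediate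
22 | (2Z)-2-(2-hydroxy-4-methylphenyl)-3-[(1S)-1-(7-methoxy-2,2-dimethyl-2H-chromen-6-yl)ethoxy]prop-2-en-1-ol | COc1cc2c(cc1[C@H](C)O/C=C(\CO)c1ccc(C)cc1O)C=CC(C)(C)O2 | target

Total step count: 12
Longest linear sequence: 9 steps (steps 1–7, 11, 12); the vinyl iodide branch is steps 8–10.

Steps most likely to fail

1. Step 4 (cycloaddition/aromatization). The silyl group may be lost from the ketene acetal before cycloaddition, the ynone may oligomerize, or the reaction may divert into a stepwise conjugate-addition/aldol manifold that draws the ketone carbon into the ring. Aromatization by loss of silanol instead of methanol would give the 7-methyl ether, which is compound 11 and is simply carried on. Fallback: the pyran ring is closed on a preformed benzene ring instead of building the arene. This fallback does not branch from a numbered compound: it replaces compounds 1–9 and sets out from purchased 1-(2,4-dihydroxyphenyl)ethan-1-one F1 and 2-methylbut-3-en-2-ol F2. Under BF3·OEt2 in dioxane these should undergo Friedel–Crafts prenylation at C5 of the ketone and ring closure through the 4-hydroxyl, giving the linear chroman, which is separated from the angular 5-hydroxy isomer by chromatography. It comes back to the route at compound 10.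

2. Step 11 (C–O coupling). The hindered secondary benzylic alkoxide may couple slowly, the alcohol may ionize or eliminate to the styrene on heating, or the aryl silyl group may transfer to the alkoxide. Fallback: the ether oxygen is attached to sp3 carbon first and the enol ether is then built by C–C bond formation. It sets out from alcohol 13 and aryl iodide 15.
   - Williamson propargylation of 13 (NaH, propargyl bromide, THF/DMF, 0 °C) should give (S)-7-methoxy-2,2-dimethyl-6-[1-(prop-2-yn-1-yloxy)ethyl]-2H-chromene F3.
   - Base-mediated isomerization (t-BuOK, 0.3 equiv, THF, rt) should give the allenyl ether (S)-7-methoxy-2,2-dimethyl-6-[1-(propa-1,2-dien-1-yloxy)ethyl]-2H-chromene F4.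
   - A palladium-catalysed three-component coupling of F4, 15 and bis(pinacolato)diboron (Pd2(dba)3, PPh3, KOAc, toluene, 50 °C) follows. The arylpalladium species should add its aryl group to the central allene carbon from the face remote from the alkoxy group, and the π-allyl intermediate should be borylated at the unsubstituted terminus. This should give 2-[(2E)-3-[(1S)-1-(7-methoxy-2,2-dimethyl-2H-chromen-6-yl)ethoxy]-2-[4-methyl-2-(triisopropylsilyloxy)phenyl]prop-2-en-1-yl]-4,4,5,5-tetramethyl-1,3,2-dioxaborolane F5, with the ether oxygen cis to CH2B. This step is the least precedented in the fallback.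
   - Oxidation with NaBO3·4H2O (THF/water, rt) should give (2Z)-3-[(1S)-1-(7-methoxy-2,2-dimethyl-2H-chromen-6-yl)ethoxy]-2-[4-methyl-2-(triisopropylsilyloxy)phenyl]prop-2-en-1-ol F6.
   - Bu4NF in THF then removes the aryl silyl group, and the fallback comes back to the route at target 22.

3. Step 9 (carbomagnesiation). The hindered ortho-silyloxy arylmagnesium may add sluggishly, or the silyl group may migrate from oxygen to carbon in the Grignard reagent on warming. Fallback: the aryl group is introduced by cross-coupling instead of as a Grignard reagent. It sets out from aryl iodide 15.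
   - Palladium-catalysed syn-hydrostannation of purchased 3-(trimethylsilyl)prop-2-yn-1-ol F7 (Bu3SnH, PdCl2(PPh3)2, THF, rt) should place tin on C2, remote from silicon, giving (2E)-2-(tributylstannyl)-3-(trimethylsilyl)prop-2-en-1-ol F8.
   - Stille coupling of F8 with 15 (Pd(PPh3)4, CuI, DMF, 60 °C) should give (2Z)-2-[4-methyl-2-(triisopropylsilyloxy)phenyl]-3-(trimethylsilyl)prop-2-en-1-ol F9 with retention.
   - Ipso-iododesilylation with N-iodosuccinimide (MeCN, 0 °C) should replace silicon by iodine with retention, and the fallback comes back to the route at vinyl iodide 19.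

Further compounds
F1 | step 4 | 1-(2,4-dihydroxyphenyl)ethan-1-one (purchased) | CC(=O)c1ccc(O)cc1O
F2 | step 4 | 2-methylbut-3-en-2-ol (purchased) | CC(C)(O)C=C
F3 | step 11 | (S)-7-methoxy-2,2-dimethyl-6-[1-(prop-2-yn-1-yloxy)ethyl]-2H-chromene | COc1cc2c(cc1[C@H](C)OCC#C)C=CC(C)(C)O2
F4 | step 11 | (S)-7-methoxy-2,2-dimethyl-6-[1-(propa-1,2-dien-1-yloxy)ethyl]-2H-chromene | COc1cc2c(cc1[C@H](C)OC=C=C)C=CC(C)(C)O2
F5 | step 11 | 2-[(2E)-3-[(1S)-1-(7-methoxy-2,2-dimethyl-2H-chromen-6-yl)ethoxy]-2-[4-methyl-2-(triisopropylsilyloxy)phenyl]prop-2-en-1-yl]-4,4,5,5-tetramethyl-1,3,2-dioxaborolane | COc1cc2c(cc1[C@H](C)O/C=C(\CB1OC(C)(C)C(C)(C)O1)c1ccc(C)cc1O[Si](C(C)C)(C(C)C)C(C)C)C=CC(C)(C)O2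
F6 | step 11 | (2Z)-3-[(1S)-1-(7-methoxy-2,2-dimethyl-2H-chromen-6-yl)ethoxy]-2-[4-methyl-2-(triisopropylsilyloxy)phenyl]prop-2-en-1-ol | COc1cc2c(cc1[C@H](C)O/C=C(\CO)c1ccc(C)cc1O[Si](C(C)C)(C(C)C)C(C)C)C=CC(C)(C)O2
F7 | step 9 | 3-(trimethylsilyl)prop-2-yn-1-ol (purchased) | C[Si](C)(C)C#CCO
F8 | step 9 | (2E)-2-(tributylstannyl)-3-(trimethylsilyl)prop-2-en-1-ol | C[Si](C)(C)/C=C(\CO)[Sn](CCCC)(CCCC)CCCC
F9 | step 9 | (2Z)-2-[4-methyl-2-(triisopropylsilyloxy)phenyl]-3-(trimethylsilyl)prop-2-en-1-ol | C[Si](C)(C)/C=C(\CO)c1ccc(C)cc1O[Si](C(C)C)(C(C)C)C(C)C
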